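Ring letters: A is the 3,5-dihydroxyphenoxy ring, B and C are the benzo rings of the dibenzofuran, D is the outer dioxin ring, E–F is the biaryl, and G and H are the terminal rings. The bonds between rings are B1–O–A, B6–O–C1 and B5–C6 (furan), C4–O–D6 and C5–O–D1 (dioxin), D5–O–E1, E6–F1, F6–O–G1 and G6–O–H1.
Enabling feature: E and F are two phloroglucinol rings bonded C–C (E6–F1) at carbons that each sit next to an ether oxygen (E1–O, F6–O). Without D and G they form a C2-symmetric 4,4',6,6'-tetraoxygenated biphenyl-2,2'-diol, so the two phenol oxygens can be tied by one CH2 and E6 and F1 then joined by oxidation.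
Cuts: first D5–O and G1–O, made by SNAr of the diol oxygens on aryl fluorides activated by CHO groups; these CHO groups later become the D2, D4 and G4 hydroxyls by Baeyer–Villiger oxidation. Then E6–F1; in the core C5–O–D1, B5–C6, B6–O–C1, C4–O–D6 and B1–O–A; in the tail G6–O–H1.
Forward: the dioxepine ring closes in step 2 and is opened in step 3, and G–H fluoride 16 is attached to one oxygen of diol 5. The core grows as the C–D ether, then the furan ring (steps 24 and 25), then the dioxin ring (step 27). Union follows in step 28, then a threefold Baeyer–Villiger oxidation and a thirteenfold demethylation.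
Stereochemistry: the target has no stereocentre, so nothing has to be set or protected.

Key step: step 2

Remark on the chemistry: the E–F axis carries four ortho oxygens and is stereogenic, but the structure is drawn without an axial descriptor, so the racemate is taken as the target.

Step 1
Reactants: 1 3,5-dimethoxyphenol (2 equiv); 2 dibromomethane
Product: 3 bis(3,5-dimethoxyphenoxy)methane
Conditions: K2CO3, DMF, 80 °C
Reagents that add atoms: none
Why: Double Williamson etherification; the aryloxymethyl bromide formed first is far more reactive than CH2Br2, so the symmetrical formaldehyde diaryl acetal should be the main product.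

Step 2
Reactants: 3 bis(3,5-dimethoxyphenoxy)methane
Product: 4 1,3,9,11-tetramethoxydibenzo[d,f][1,3]dioxepine
Conditions: PhI(OCOCF3)2 (1.1 equiv), BF3·OEt2 (2.2 equiv), CH2Cl2 (2 mM, slow addition of 3), −78 to −40 °C
Reagents that add atoms: none
Why: The BF3-activated trivalent iodine reagent takes one electron from one trialkoxyarene ring, the radical cation is attacked by the ortho carbon of the tethered ring, and loss of a second electron and of two protons restores both arenes and leaves the E6–F1 bond. The closest known reaction type is the intramolecular oxidative biaryl coupling of phenol ethers bridged through silicon or acetal tethers, brought about by trivalent iodine reagents or MoCl5. The single new ring is the seven-membered 1,3-dioxepine, closed by aryl–aryl C–C bond formation between the two carbons ortho to the O–CH2–O bridge. No stereocentre is created, and the bridged biaryl axis forms as a racemate. The selectivity needed is ortho–ortho coupling in preference to reaction at the equally activated carbon between the two methoxy groups: the one-carbon bridge lets only the ortho carbons reach each other, the two ortho positions of each ring are equivalent, and high dilution at low temperature holds back intermolecular coupling and attack of the iodine centre on the ring.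

Step 3
Reactants: 4 1,3,9,11-tetramethoxydibenzo[d,f][1,3]dioxepine
Product: 5 4,4',6,6'-tetramethoxybiphenyl-2,2'-diol
Conditions: HS(CH2)3SH (1.5 equiv), BF3·OEt2, CH2Cl2, 0 °C to rt
Reagents that add atoms: none
Why: Lewis-acid transthioacetalisation (hard acid, soft nucleophile): BF3 ionises the twisted O–CH2–O bridge and the dithiol carries the CH2 away as 1,3-dithiane before it can alkylate the electron-rich rings, while aryl methyl ethers survive this acid at room temperature.

Step 4
Reactants: 6 3,5-dimethoxybenzaldehyde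
Product: 7 2-(3,5-dimethoxyphenyl)-1,3-dioxolane
Conditions: ethylene glycol, TsOH·H2O (cat.), toluene, reflux, azeotropic removal of water
Reagents that add atoms: ethylene glycol, OCCO
Why: Acid-catalysed acetalisation driven by water removal masks the formyl group for the organolithium step.

Step 5
Reactants: 7 2-(3,5-dimethoxyphenyl)-1,3-dioxolane
Product: 9 2-(4-fluoro-3,5-dimethoxyphenyl)-1,3-dioxolane, via aryllithium 8 (not isolated)
Conditions: n-BuLi, THF, 0 °C to rt; then NFSI, −78 °C to rt
Reagents that add atoms: N-fluorobenzenesulfonimide (NFSI), O=S(=O)(c1ccccc1)N(F)S(=O)(=O)c1ccccc1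
Why: Directed ortho-metalation goes to the carbon flanked by both methoxy groups (cooperative direction, the dioxolane being the weaker director), and electrophilic fluorination of the aryllithium by the N–F reagent installs the future leaving group.

Step 6
Reactants: 9 2-(4-fluoro-3,5-dimethoxyphenyl)-1,3-dioxolane
Product: 10 4-fluoro-3,5-dimethoxybenzaldehyde
Conditions: 1 M HCl, THF, rt
Reagents that add atoms: water, O
Why: Acid hydrolysis of the dioxolane releases the formyl group para to fluorine, which turns 10 into the SNAr electrophile for ring H.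

Step 7
Reactants: 9 2-(4-fluoro-3,5-dimethoxyphenyl)-1,3-dioxolane
Product: 11 5-(1,3-dioxolan-2-yl)-2-fluoro-3-methoxyphenol
Conditions: EtSNa, DMF, 110 °C
Reagents that add atoms: none
Why: Thiolate SN2 demethylation of an aryl methyl ether stops at the monophenol because the phenoxide formed resists a second cleavage, and the fluoride is safe because the masked aldehyde gives it no acceptor activation.

Step 8
Reactants: 11 5-(1,3-dioxolan-2-yl)-2-fluoro-3-methoxyphenol; 10 4-fluoro-3,5-dimethoxybenzaldehyde
Product: 12 4-[5-(1,3-dioxolan-2-yl)-2-fluoro-3-methoxyphenoxy]-3,5-dimethoxybenzaldehyde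
Conditions: K2CO3, DMF, 120 °C
Reagents that add atoms: none
Why: SNAr etherification forming G6–O–H1: only the fluoride of 10 is para to a formyl group, whereas the fluoride on the acetal-bearing ring of 11 and 12 is unactivated, so self-condensation and over-reaction are excluded.

Step 9
Reactants: 12 4-[5-(1,3-dioxolan-2-yl)-2-fluoro-3-methoxyphenoxy]-3,5-dimethoxybenzaldehyde
Product: 14 4-[5-(1,3-dioxolan-2-yl)-2-fluoro-3-methoxyphenoxy]-3,5-dimethoxyphenol, via aryl formate 13 (not isolated)
Conditions: mCPBA (pre-dried), CH2Cl2, 0 °C to rt; then K2CO3 (cat.), MeOH, rt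
Reagents that add atoms: mCPBA, OOC(=O)c1cccc(Cl)c1
Why: Baeyer–Villiger oxidation of an electron-rich benzaldehyde (aryl migration favoured by the para aryloxy group) followed by methanolysis of the formate, the peracid variant of the Dakin sequence, puts the H4 oxygen in place.

Step 10
Reactants: 14 4-[5-(1,3-dioxolan-2-yl)-2-fluoro-3-methoxyphenoxy]-3,5-dimethoxyphenol
Product: 16 4-fluoro-3-methoxy-5-(2,4,6-trimethoxyphenoxy)benzaldehyde, via trimethoxyphenyl ether acetal 15 (not isolated)
Conditions: MeI, K2CO3, acetone, reflux; then 1 M HCl, THF, rt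
Reagents that add atoms: iodomethane, CI; water, O
Why: Williamson methylation completes the 2,4,6-trimethoxyphenoxy ring H, and acid hydrolysis of the dioxolane then switches on the G1 fluoride by unmasking the para formyl group.

Step 11
Reactants: 5 4,4',6,6'-tetramethoxybiphenyl-2,2'-diol (3 equiv); 16 4-fluoro-3-methoxy-5-(2,4,6-trimethoxyphenoxy)benzaldehyde
Product: 17 4-[(2'-hydroxy-4,4',6,6'-tetramethoxybiphenyl-2-yl)oxy]-3-methoxy-5-(2,4,6-trimethoxyphenoxy)benzaldehyde
Conditions: Cs2CO3 (1.2 equiv), DMSO, 110 °C; excess 5 recovered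
Reagents that add atoms: none
Why: SNAr etherification forming F6–O–G1: the monophenoxide of the C2-symmetric diol attacks the fluoride para to CHO, the excess of diol keeps the reaction at the mono-ether stage, and any Smiles-type aryl shift between the two equivalent oxygens is degenerate.

Step 12
Reactants: 11 5-(1,3-dioxolan-2-yl)-2-fluoro-3-methoxyphenol
Product: 18 4-fluoro-3-hydroxy-5-methoxybenzaldehyde
Conditions: 1 M HCl, THF, rt
Reagents that add atoms: water, O
Why: Acid hydrolysis of the dioxolane gives the free hydroxy aldehyde that serves as ring C (CHO at C1, OMe at C3, F at C4, OH at C5).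

Step 13
Reactants: 18 4-fluoro-3-hydroxy-5-methoxybenzaldehyde
Product: 19 2-bromo-4-fluoro-3-hydroxy-5-methoxybenzaldehyde
Conditions: NBS (1.0 equiv), i-Pr2NH (10 mol %), CH2Cl2, 0 °C
Reagents that add atoms: N-bromosuccinimide, O=C1CCC(=O)N1Br
Why: Amine-mediated ortho-selective electrophilic bromination of a phenol: the only free position ortho to the hydroxyl, which is also para to the methoxy group, is C6 of ring C, the carbon that will later bond to B5.

Step 14
Reactants: 19 2-bromo-4-fluoro-3-hydroxy-5-methoxybenzaldehyde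
Product: 20 2-bromo-4-fluoro-5-methoxy-3-(methoxymethoxy)benzaldehyde
Conditions: MOMCl, i-Pr2NEt, CH2Cl2, 0 °C to rt
Reagents that add atoms: chloromethyl methyl ether, COCCl
Why: Standard methoxymethyl protection of the acidic phenol gives a group that is inert to base, peracid, copper and palladium and that offers no arene C–H bond to the later palladium step.

Step 15
Reactants: 21 2,4-difluoro-3-methoxybenzaldehyde
Product: 22 2-(2,4-difluoro-3-methoxyphenyl)-1,3-dioxolane
Conditions: ethylene glycol, TsOH·H2O (cat.), toluene, reflux, azeotropic removal of water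
Reagents that add atoms: ethylene glycol, OCCO
Why: Acid-catalysed acetalisation masks the aldehyde before lithiation.

Step 16
Reactants: 22 2-(2,4-difluoro-3-methoxyphenyl)-1,3-dioxolane
Product: 24 5-(1,3-dioxolan-2-yl)-2,4-difluoro-3-methoxybenzaldehyde, via aryllithium 23 (not isolated)
Conditions: LDA, THF, −78 °C; then DMF, −78 °C to 0 °C; aq. work-up
Reagents that add atoms: N,N-dimethylformamide, CN(C)C=O
Why: Fluorine-directed ortho-lithiation removes the only proton next to a fluorine (it is also para to the other fluorine), and formylation with DMF supplies the second carbonyl carbon of the symmetric ring D.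

Step 17
Reactants: 24 5-(1,3-dioxolan-2-yl)-2,4-difluoro-3-methoxybenzaldehyde
Product: 25 2,2'-(4,6-difluoro-5-methoxy-1,3-phenylene)bis(1,3-dioxolane)
Conditions: ethylene glycol, TsOH·H2O (cat.), toluene, reflux, azeotropic removal of water
Reagents that add atoms: ethylene glycol, OCCO
Why: The second acetalisation restores the local symmetry of ring D and removes all acceptor activation from both fluorides.

Step 18
Reactants: 25 2,2'-(4,6-difluoro-5-methoxy-1,3-phenylene)bis(1,3-dioxolane)
Product: 26 3,5-bis(1,3-dioxolan-2-yl)-2,6-difluorophenol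
Conditions: EtSNa, DMF, 90 °C
Reagents that add atoms: none
Why: Thiolate SN2 demethylation is easy here because the departing 2,6-difluorophenoxide is a stabilised anion, and the unactivated fluorides and the acetals tolerate the thiolate.

Step 19
Reactants: 20 2-bromo-4-fluoro-5-methoxy-3-(methoxymethoxy)benzaldehyde; 26 3,5-bis(1,3-dioxolan-2-yl)-2,6-difluorophenol
Product: 27 4-[3,5-bis(1,3-dioxolan-2-yl)-2,6-difluorophenoxy]-2-bromo-5-methoxy-3-(methoxymethoxy)benzaldehyde
Conditions: Cs2CO3, DMSO, 110 °C
Reagents that add atoms: none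
Why: SNAr etherification forming C4–O–D6: the fluoride of 20 is para to CHO, whereas both fluorides of 26 and of product 27 lack an acceptor, and fluoride leaves much faster than the bromide ortho to CHO.

Step 20
Reactants: 27 4-[3,5-bis(1,3-dioxolan-2-yl)-2,6-difluorophenoxy]-2-bromo-5-methoxy-3-(methoxymethoxy)benzaldehyde
Product: 29 4-[3,5-bis(1,3-dioxolan-2-yl)-2,6-difluorophenoxy]-2-bromo-5-methoxy-3-(methoxymethoxy)phenol, via aryl formate 28 (not isolated)
Conditions: mCPBA (pre-dried), CH2Cl2, 0 °C to rt; then K2CO3 (cat.), MeOH, rt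
Reagents that add atoms: mCPBA, OOC(=O)c1cccc(Cl)c1
Why: Baeyer–Villiger oxidation and formate methanolysis turn the spent activating group into the C1 hydroxyl (aryl migration favoured by the para aryloxy group), while the ring D aldehydes stay hidden as acetals.

Step 21
Reactants: 30 5-iodovanillin (4-hydroxy-3-iodo-5-methoxybenzaldehyde); 31 (3,5-dimethoxyphenyl)boronic acid
Product: 32 4-(3,5-dimethoxyphenoxy)-3-iodo-5-methoxybenzaldehyde
Conditions: Cu(OAc)2 (1 equiv), pyridine, 4 Å molecular sieves, CH2Cl2, air, rt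
Reagents that add atoms: none
Why: Chan–Lam coupling forming B1–O–A: the unhindered arylboronic acid is transferred by Cu(OAc)2 at room temperature to the di-ortho-substituted phenol, under conditions that leave the aryl iodide and the aldehyde untouched.

Step 22
Reactants: 32 4-(3,5-dimethoxyphenoxy)-3-iodo-5-methoxybenzaldehyde
Product: 34 4-(3,5-dimethoxyphenoxy)-3-iodo-5-methoxyphenol, via aryl formate 33 (not isolated)
Conditions: mCPBA, CH2Cl2, 0 °C to rt, thiosulfate wash; then K2CO3 (cat.), MeOH, rt
Reagents that add atoms: mCPBA, OOC(=O)c1cccc(Cl)c1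
Why: Baeyer–Villiger oxidation and formate methanolysis convert the formyl group into the B4 hydroxyl (aryl migration favoured by the para aryloxy group), and the reductive wash returns any iodine oxidised by the peracid to the aryl iodide.

Step 23
Reactants: 34 4-(3,5-dimethoxyphenoxy)-3-iodo-5-methoxyphenol
Product: 35 2-(3,5-dimethoxyphenoxy)-1-iodo-3,5-dimethoxybenzene
Conditions: MeI, K2CO3, acetone, reflux
Reagents that add atoms: iodomethane, CI
Why: Williamson methylation caps the only free phenol, so that 29 is the sole nucleophile in the next coupling.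

Step 24
Reactants: 29 4-[3,5-bis(1,3-dioxolan-2-yl)-2,6-difluorophenoxy]-2-bromo-5-methoxy-3-(methoxymethoxy)phenol; 35 2-(3,5-dimethoxyphenoxy)-1-iodo-3,5-dimethoxybenzene
Product: 36 2,2'-{5-[3-bromo-4-[2-(3,5-dimethoxyphenoxy)-3,5-dimethoxyphenoxy]-6-methoxy-2-(methoxymethoxy)phenoxy]-4,6-difluoro-1,3-phenylene}bis(1,3-dioxolane)
Conditions: CuI (20 mol %), N,N-dimethylglycine hydrochloride (40 mol %), Cs2CO3, 1,4-dioxane, 90 °C, argon
Reagents that add atoms: none
Why: Ligand-accelerated Ullmann ether synthesis forming B6–O–C1: CuI engages the aryl iodide of 35 much faster than the bromide of 29, which is flanked by two oxygens and sits on the electron-rich phenoxide ring.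

Step 25
Reactants: 36 open A–B–C–D bromide
Product: 37 8-[3,5-bis(1,3-dioxolan-2-yl)-2,6-difluorophenoxy]-4-(3,5-dimethoxyphenoxy)-1,3,7-trimethoxy-9-(methoxymethoxy)dibenzofuran
Conditions: Pd(OAc)2 (10 mol %), PCy3·HBF4 (20 mol %), PivOH (30 mol %), K2CO3, DMA, 130 °C
Reagents that add atoms: none
Why: Palladium-catalysed intramolecular direct arylation (oxidative addition into C6–Br, carboxylate-assisted concerted metalation–deprotonation at B5–H, reductive elimination) closes the furan ring, and B5 is the only C–H within reach because B1 is substituted.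

Step 26
Reactants: 37 protected dibenzofuran
Product: 38 5-{[4-(3,5-dimethoxyphenoxy)-9-hydroxy-1,3,7-trimethoxydibenzofuran-8-yl]oxy}-4,6-difluorobenzene-1,3-dicarbaldehyde
Conditions: 3 M HCl, THF, 45 °C
Reagents that add atoms: water, O
Why: Aqueous acid hydrolysis removes the two dioxolanes and the methoxymethyl ether in one operation, and no SNAr can start as long as the medium is acidic.

Step 27
Reactants: 38 hydroxy difluoro dialdehyde
Product: 39 core fluoride: benzofuro[3,2-a]dibenzo[b,e][1,4]dioxine with CHO at D2 and D4, F at D5, OMe at B2, B4 and C3, and the 3,5-dimethoxyphenoxy group at B1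
Conditions: K2CO3, DMF (5 mM), rt to 40 °C
Reagents that add atoms: none
Why: Intramolecular SNAr closes the six-membered dioxin ring: the C5 phenoxide attacks a fluoride that is ortho to one CHO and para to the other, and since D1 and D5 are related by the local symmetry of ring D either attack gives the same product with the required orientation (D6 on the C4 oxygen).

Step 28
Reactants: 39 core fluoride; 17 E–F–G–H phenol
Product: 40 permethylated octamer trialdehyde (CHO at D2/D4/G4)
Conditions: K2CO3, DMF, 50 °C
Reagents that add atoms: none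
Why: SNAr etherification forming D5–O–E1: the remaining fluoride is activated by two formyl groups, so the hindered phenoxide of 17 can react at a temperature at which the aryloxy groups on the activated rings are not exchanged.

Step 29
Reactants: 40 permethylated octamer trialdehyde
Product: 42 target tridecamethyl ether (free OH only at D2/D4/G4), via tris(formate) 41 (not isolated)
Conditions: mCPBA (4 equiv), CH2Cl2, 0 °C to rt; then K2CO3 (cat.), degassed MeOH, 0 °C, argon
Reagents that add atoms: mCPBA, OOC(=O)c1cccc(Cl)c1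
Why: Threefold Baeyer–Villiger oxidation: each formyl group has an aryloxy group ortho or para to it that favours aryl migration, and mild methanolysis of the formates under argon frees the D2, D4 and G4 hydroxyls.

Step 30
Reactants: 42 target tridecamethyl ether
Product: 43 CNP0192765.0 (target, racemic at the E–F axis)
Conditions: BBr3 (40 equiv), CH2Cl2, −78 °C to rt, argon; then H2O
Reagents that add atoms: none
Why: Lewis-acid cleavage of aryl methyl ethers with BBr3 removes all thirteen methyl groups, whereas the diaryl ether, dioxin and furan C–O bonds offer no sp3 carbon for bromide to attack.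

Compound list
1 | 3,5-dimethoxyphenol | COc1cc(O)cc(OC)c1 | starting material
2 | dibromomethane | BrCBr | starting material
3 | bis(3,5-dimethoxyphenoxy)methane | COc1cc(OC)cc(OCOc2cc(OC)cc(OC)c2)c1 | intermediate
4 | 1,3,9,11-tetramethoxydibenzo[d,f][1,3]dioxepine | COc1cc(OC)c2c(c1)OCOc1cc(OC)cc(OC)c1-2 | intermediate
5 | 4,4',6,6'-tetramethoxybiphenyl-2,2'-diol | COc1cc(O)c(c(OC)c1)-c1c(O)cc(OC)cc1OC | intermediate
6 | 3,5-dimethoxybenzaldehyde | COc1cc(C=O)cc(OC)c1 | starting material
7 | 2-(3,5-dimethoxyphenyl)-1,3-dioxolane | COc1cc(cc(OC)c1)C1OCCO1 | intermediate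
8 | [4-(1,3-dioxolan-2-yl)-2,6-dimethoxyphenyl]lithium | [Li]c1c(OC)cc(cc1OC)C1OCCO1 | intermediate
9 | 2-(4-fluoro-3,5-dimethoxyphenyl)-1,3-dioxolane | COc1cc(cc(OC)c1F)C1OCCO1 | intermediate
10 | 4-fluoro-3,5-dimethoxybenzaldehyde | COc1cc(C=O)cc(OC)c1F | intermediate
11 | 5-(1,3-dioxolan-2-yl)-2-fluoro-3-methoxyphenol | COc1cc(cc(O)c1F)C1OCCO1 | intermediate
12 | 4-[5-(1,3-dioxolan-2-yl)-2-fluoro-3-methoxyphenoxy]-3,5-dimethoxybenzaldehyde | O=Cc1cc(OC)c(Oc2cc(cc(OC)c2F)C2OCCO2)c(OC)c1 | intermediate
13 | 4-[5-(1,3-dioxolan-2-yl)-2-fluoro-3-methoxyphenoxy]-3,5-dimethoxyphenyl formate | O=COc1cc(OC)c(Oc2cc(cc(OC)c2F)C2OCCO2)c(OC)c1 | intermediate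
14 | 4-[5-(1,3-dioxolan-2-yl)-2-fluoro-3-methoxyphenoxy]-3,5-dimethoxyphenol | Oc1cc(OC)c(Oc2cc(cc(OC)c2F)C2OCCO2)c(OC)c1 | intermediate
15 | 2-[4-fluoro-3-methoxy-5-(2,4,6-trimethoxyphenoxy)phenyl]-1,3-dioxolane | COc1cc(OC)c(Oc2cc(cc(OC)c2F)C2OCCO2)c(OC)c1 | intermediate
16 | 4-fluoro-3-methoxy-5-(2,4,6-trimethoxyphenoxy)benzaldehyde | COc1cc(OC)c(Oc2cc(C=O)cc(OC)c2F)c(OC)c1 | intermediate
17 | 4-[(2'-hydroxy-4,4',6,6'-tetramethoxybiphenyl-2-yl)oxy]-3-methoxy-5-(2,4,6-trimethoxyphenoxy)benzaldehyde | COc1cc(O)c(c(OC)c1)-c1c(OC)cc(OC)cc1Oc1c(OC)cc(C=O)cc1Oc1c(OC)cc(OC)cc1OC | intermediate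
18 | 4-fluoro-3-hydroxy-5-methoxybenzaldehyde | COc1cc(C=O)cc(O)c1F | intermediate
19 | 2-bromo-4-fluoro-3-hydroxy-5-methoxybenzaldehyde | COc1cc(C=O)c(Br)c(O)c1F | intermediate
20 | 2-bromo-4-fluoro-5-methoxy-3-(methoxymethoxy)benzaldehyde | COCOc1c(Br)c(C=O)cc(OC)c1F | intermediate
21 | 2,4-difluoro-3-methoxybenzaldehyde | COc1c(F)ccc(C=O)c1F | starting material
22 | 2-(2,4-difluoro-3-methoxyphenyl)-1,3-dioxolane | COc1c(F)ccc(C2OCCO2)c1F | intermediate
23 | [5-(1,3-dioxolan-2-yl)-2,4-difluoro-3-methoxyphenyl]lithium | COc1c(F)c([Li])cc(C2OCCO2)c1F | intermediate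
24 | 5-(1,3-dioxolan-2-yl)-2,4-difluoro-3-methoxybenzaldehyde | COc1c(F)c(C=O)cc(C2OCCO2)c1F | intermediate
25 | 2,2'-(4,6-difluoro-5-methoxy-1,3-phenylene)bis(1,3-dioxolane) | COc1c(F)c(cc(C2OCCO2)c1F)C1OCCO1 | intermediate
26 | 3,5-bis(1,3-dioxolan-2-yl)-2,6-difluorophenol | Oc1c(F)c(cc(C2OCCO2)c1F)C1OCCO1 | intermediate
27 | 4-[3,5-bis(1,3-dioxolan-2-yl)-2,6-difluorophenoxy]-2-bromo-5-methoxy-3-(methoxymethoxy)benzaldehyde | COCOc1c(Br)c(C=O)cc(OC)c1Oc1c(F)c(cc(C2OCCO2)c1F)C1OCCO1 | intermediate
28 | 4-[3,5-bis(1,3-dioxolan-2-yl)-2,6-difluorophenoxy]-2-bromo-5-methoxy-3-(methoxymethoxy)phenyl formate | COCOc1c(Br)c(OC=O)cc(OC)c1Oc1c(F)c(cc(C2OCCO2)c1F)C1OCCO1 | intermediate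
29 | 4-[3,5-bis(1,3-dioxolan-2-yl)-2,6-difluorophenoxy]-2-bromo-5-methoxy-3-(methoxymethoxy)phenol | COCOc1c(Br)c(O)cc(OC)c1Oc1c(F)c(cc(C2OCCO2)c1F)C1OCCO1 | intermediate
30 | 5-iodovanillin (4-hydroxy-3-iodo-5-methoxybenzaldehyde) | COc1cc(C=O)cc(I)c1O | starting material
31 | (3,5-dimethoxyphenyl)boronic acid | COc1cc(cc(OC)c1)B(O)O | starting material
32 | 4-(3,5-dimethoxyphenoxy)-3-iodo-5-methoxybenzaldehyde | COc1cc(OC)cc(Oc2c(I)cc(C=O)cc2OC)c1 | intermediate
33 | 4-(3,5-dimethoxyphenoxy)-3-iodo-5-methoxyphenyl formate | COc1cc(OC)cc(Oc2c(I)cc(OC=O)cc2OC)c1 | intermediate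
34 | 4-(3,5-dimethoxyphenoxy)-3-iodo-5-methoxyphenol | COc1cc(OC)cc(Oc2c(I)cc(O)cc2OC)c1 | intermediate
35 | 2-(3,5-dimethoxyphenoxy)-1-iodo-3,5-dimethoxybenzene | COc1cc(OC)cc(Oc2c(I)cc(OC)cc2OC)c1 | intermediate
36 | 2,2'-{5-[3-bromo-4-[2-(3,5-dimethoxyphenoxy)-3,5-dimethoxyphenoxy]-6-methoxy-2-(methoxymethoxy)phenoxy]-4,6-difluoro-1,3-phenylene}bis(1,3-dioxolane) | COc1cc(OC)cc(Oc2c(OC)cc(OC)cc2Oc2cc(OC)c(Oc3c(F)c(cc(C4OCCO4)c3F)C3OCCO3)c(OCOC)c2Br)c1 | intermediate
37 | 8-[3,5-bis(1,3-dioxolan-2-yl)-2,6-difluorophenoxy]-4-(3,5-dimethoxyphenoxy)-1,3,7-trimethoxy-9-(methoxymethoxy)dibenzofuran | COc1cc(OC)cc(Oc2c(OC)cc(OC)c3c2oc2cc(OC)c(Oc4c(F)c(cc(C5OCCO5)c4F)C4OCCO4)c(OCOC)c23)c1 | intermediate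
38 | 5-{[4-(3,5-dimethoxyphenoxy)-9-hydroxy-1,3,7-trimethoxydibenzofuran-8-yl]oxy}-4,6-difluorobenzene-1,3-dicarbaldehyde | COc1cc(OC)cc(Oc2c(OC)cc(OC)c3c2oc2cc(OC)c(Oc4c(F)c(C=O)cc(C=O)c4F)c(O)c23)c1 | intermediate
39 | A–B–C–D core fluoride (benzofurodibenzodioxine; CHO at D2 and D4, F at D5, OMe at B2, B4, C3, 3,5-dimethoxyphenoxy at B1) | COc1cc(OC)cc(Oc2c(OC)cc(OC)c3c2oc2cc(OC)c4c(c23)Oc2c(C=O)cc(C=O)c(F)c2O4)c1 | intermediate
40 | permethylated octamer trialdehyde (CHO at D2, D4, G4; thirteen OMe) | COc1cc(OC)cc(Oc2c(OC)cc(OC)c3c2oc2cc(OC)c4c(c23)Oc2c(C=O)cc(C=O)c(Oc3cc(OC)cc(OC)c3-c3c(OC)cc(OC)cc3Oc3c(OC)cc(C=O)cc3Oc3c(OC)cc(OC)cc3OC)c2O4)c1 | intermediate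
41 | tris(formate) of 42 (OCHO at D2, D4, G4) | COc1cc(OC)cc(Oc2c(OC)cc(OC)c3c2oc2cc(OC)c4c(c23)Oc2c(OC=O)cc(OC=O)c(Oc3cc(OC)cc(OC)c3-c3c(OC)cc(OC)cc3Oc3c(OC)cc(OC=O)cc3Oc3c(OC)cc(OC)cc3OC)c2O4)c1 | intermediate
42 | target tridecamethyl ether (free OH at D2, D4, G4) | COc1cc(OC)cc(Oc2c(OC)cc(OC)c3c2oc2cc(OC)c4c(c23)Oc2c(O)cc(O)c(Oc3cc(OC)cc(OC)c3-c3c(OC)cc(OC)cc3Oc3c(OC)cc(O)cc3Oc3c(OC)cc(OC)cc3OC)c2O4)c1 | intermediate
43 | CNP0192765.0 | Oc1cc(O)cc(Oc2c(O)cc(O)c3c2oc2cc(O)c4c(c23)Oc2c(O)cc(O)c(Oc3cc(O)cc(O)c3-c3c(O)cc(O)cc3Oc3c(O)cc(O)cc3Oc3c(O)cc(O)cc3O)c2O4)c1 | target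

Total step count: 30.
Longest linear sequence: 15 steps (6 → 7 → 9 → 11 → 18 → 19 → 20 → 27 → 29 → 36 → 37 → 38 → 39 → 40 → 42 → 43, that is steps 4, 5, 7, 12, 13, 14, 19, 20 and 24–30).

Steps most likely to fail

Step 2. Phloroglucinol ethers are strongly nucleophilic at carbon. The iodine centre may therefore bond to a ring carbon by ligand exchange instead of taking an electron. The more easily oxidised biaryl product may be oxidised further, or the rings may couple between molecules at the carbon between the methoxy groups. The fallback sets out from 1 and rejoins the route at 4, and it fixes the coupling site by halogen position rather than by oxidation. Iodination of 1 ortho to the hydroxyl (NIS, MeCN, 0 °C, para isomer removed at this simple stage) should give 2-iodo-3,5-dimethoxyphenol F1. Alkylation of two equivalents of F1 with 2 (K2CO3, DMF) gives bis(2-iodo-3,5-dimethoxyphenoxy)methane F2. An intramolecular Ullmann biaryl coupling with activated copper powder in DMF at 140 °C then closes the same seven-membered ring to 4.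

Step 19. The weakly nucleophilic 2,6-difluorophenoxide may displace the fluoride flanked by two alkoxy groups too slowly. At the temperatures then needed, loss of the bromide ortho to CHO and degradation of the aldehyde would compete. The fallback sets out from 20 and rejoins at 27, and it changes the activating group. Knoevenagel condensation of 20 with malononitrile (piperidine cat., EtOH) gives {[2-bromo-4-fluoro-5-methoxy-3-(methoxymethoxy)phenyl]methylidene}propanedinitrile F3, whose dicyanovinyl group is an acceptor of nearly nitro strength. SNAr with 26 (K2CO3, dry DMF, 40–60 °C) gives the aryl ether {[4-[3,5-bis(1,3-dioxolan-2-yl)-2,6-difluorophenoxy]-2-bromo-5-methoxy-3-(methoxymethoxy)phenyl]methylidene}propanedinitrile F4. Retro-Knoevenagel hydrolysis (aq. NaOH, THF, 40 °C), to which acetals and the methoxymethyl ether are inert, returns the aldehyde 27.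

Step 30. Partly cleaved boron aryloxides may precipitate and stop the thirteenfold ether cleavage short. The free hexadecaphenol may also be oxidised by air or lost on silica during isolation. The fallback sets out from 42 and rejoins at 43, and it replaces direct isolation by capture and release. The crude product of the BBr3 cleavage is peracetylated at once (Ac2O, pyridine, argon) to the target hexadecaacetate F5, which is stable and can be chromatographed. Under-cleaved fractions are separated there and resubmitted. Acid-catalysed methanolysis of pure F5 (HCl, degassed MeOH, argon) followed by evaporation gives 43 without chromatography of the free phenol.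

Further compounds
F1 | step 2 | 2-iodo-3,5-dimethoxyphenol | COc1cc(O)c(I)c(OC)c1
F2 | step 2 | bis(2-iodo-3,5-dimethoxyphenoxy)methane | COc1cc(OC)c(I)c(OCOc2cc(OC)cc(OC)c2I)c1
F3 | step 19 | {[2-bromo-4-fluoro-5-methoxy-3-(methoxymethoxy)phenyl]methylidene}propanedinitrile | COCOc1c(Br)c(C=C(C#N)C#N)cc(OC)c1F
F4 | step 19 | {[4-[3,5-bis(1,3-dioxolan-2-yl)-2,6-difluorophenoxy]-2-bromo-5-methoxy-3-(methoxymethoxy)phenyl]methylidene}propanedinitrile | COCOc1c(Br)c(C=C(C#N)C#N)cc(OC)c1Oc1c(F)c(cc(C2OCCO2)c1F)C1OCCO1
F5 | step 30 | target hexadecaacetate | CC(=O)Oc1cc(OC(C)=O)cc(Oc2c(OC(C)=O)cc(OC(C)=O)c3c2oc2cc(OC(C)=O)c4c(c23)Oc2c(OC(C)=O)cc(OC(C)=O)c(Oc3cc(OC(C)=O)cc(OC(C)=O)c3-c3c(OC(C)=O)cc(OC(C)=O)cc3Oc3c(OC(C)=O)cc(OC(C)=O)cc3Oc3c(OC(C)=O)cc(OC(C)=O)cc3OC(C)=O)c2O4)c1
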